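**Retrosynthetic overview**
1. Trachelogenin ⇐ one-pot hydrogenolysis (ArC=O → ArCH2, OBn → OH) of a 3-aroyl-3-hydroxy lactone.
2. Key disconnection, C3–C(aryl carbonyl): the acyl anion of O-benzylvanillin (as its Breslow intermediate) adds to the C3 ketone of racemising 4-(3,4-dimethoxybenzyl)oxolane-2,3-dione. Two carbonyl carbons are joined, and a chiral carbene sets C3 and C4 together by dynamic kinetic resolution.
3. Keto lactone (handled as its achiral enol) ⇐ oxalyl Claisen adduct + formaldehyde. This closes the lactone, the only ring formed, before the key step.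
4. Claisen adduct ⇐ methyl 3-(3,4-dimethoxyphenyl)propanoate + dimethyl oxalate.

Assumption: methyl ester 1 is bought as catalogued; if only the acid is to hand, one esterification (MeOH, H2SO4) precedes step 1.
Assumption: the triazolium salt is used as the enantiomer that selects (4S)-7; both enantiomers are commercial, and the first run shows the sense.

**Step 1**
Reactants: 1 methyl 3-(3,4-dimethoxyphenyl)propanoate; 2 dimethyl oxalate
Product: 3 dimethyl 2-[(3,4-dimethoxyphenyl)methyl]-3-oxobutanedioate (racemic)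
Conditions: NaOMe (1.2 equiv), Et2O, 0 °C → rt, 16 h; then 1 M HCl, 0 °C
Reagents that add atoms: none
Why: Crossed Claisen condensation in which only 1 can enolise, dimethyl oxalate is the more electrophilic partner and deprotonation of the β-keto ester product drives the equilibrium; the one stereocentre formed is racemic and is erased in step 2.

**Step 2**
Reactants: 3 dimethyl 2-[(3,4-dimethoxyphenyl)methyl]-3-oxobutanedioate
Product: 5 4-[(3,4-dimethoxyphenyl)methyl]-3-hydroxyfuran-2(5H)-one, via dioxolactone ester 4 (not isolated)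
Conditions: 37% aq. HCHO (1.1 equiv), K2CO3 (0.2 equiv), THF/H2O, 0 °C → rt, 3 h; extractive removal of excess HCHO; then 2 M H2SO4/dioxane 1:1, 100 °C, 6 h
Reagents that add atoms: formaldehyde, C=O
Why: Aldol hydroxymethylation at the doubly activated carbon, after which the new CH2OH closes the five-membered lactone onto the oxalyl ester (4), and acid hydrolysis of the remaining ester with decarboxylation of the β-keto acid leaves the α-keto lactone, which rests as the achiral enol 5 so that no stereocentre exists yet.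

**Step 3**
Reactants: 5 4-[(3,4-dimethoxyphenyl)methyl]-3-hydroxyfuran-2(5H)-one; 6 4-(benzyloxy)-3-methoxybenzaldehyde
Product: 9 (3R,4S)-3-[4-(benzyloxy)-3-methoxybenzoyl]-4-[(3,4-dimethoxyphenyl)methyl]-3-hydroxyoxolan-2-one, via keto tautomer 7 (not isolated), via Breslow intermediate 8 (not isolated)
Conditions: 6 (1.5 equiv), cis-2-(pentafluorophenyl)-5a,10b-dihydro-4H,6H-indeno[2,1-b][1,2,4]triazolo[4,3-d][1,4]oxazin-2-ium tetrafluoroborate (C18H11BF9N3O, 15 mol%) of the hand that gives (3R,4S)-9, i-Pr2NEt (0.5 equiv), 4 Å molecular sieves, t-BuOMe, 23 °C, 24–48 h, Ar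
Reagents that add atoms: none
Why: Proposed new method: the carbene turns aldehyde 6 into Breslow intermediate 8, an acyl anion equivalent that attacks the electrophilic C3 ketone of keto tautomer 7 (present in small amount and racemising through enol 5 under the amine base) on the ring face anti to the C4 benzyl group, so the aroyl group ends trans and the new hydroxyl cis to that benzyl, while the chiral carbene selects the (4S) enantiomer of 7 so that C3 and C4 are fixed together in a carbene-catalysed aldehyde–ketone crossed benzoin run as a dynamic kinetic resolution; the closest known reaction type is the carbene-catalysed dynamic kinetic asymmetric cross-benzoin of aldehydes with racemic β-stereogenic (β-halo) α-keto esters, extended here to a cyclic β-alkyl α-keto lactone.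

**Step 4**
Reactants: 9 (3R,4S)-3-[4-(benzyloxy)-3-methoxybenzoyl]-4-[(3,4-dimethoxyphenyl)methyl]-3-hydroxyoxolan-2-one
Product: 12 trachelogenin [(3S,4S)-4-[(3,4-dimethoxyphenyl)methyl]-3-hydroxy-3-[(4-hydroxy-3-methoxyphenyl)methyl]oxolan-2-one], via phenol ketone 10 (not isolated), via benzylic alcohol 11 (not isolated)
Conditions: H2 (5 bar), 10% Pd/C (10 mol% Pd), AcOH/EtOAc 1:1, 50 °C, 24 h
Reagents that add atoms: none
Why: Catalytic hydrogenolysis cleaves the benzyl ether, reduces the electron-rich aryl ketone to the benzylic alcohol and removes that C–O bond (activated by the para phenol) to give CH2, while the non-benzylic tertiary alcohol, the lactone and both stereocentres (C3 quaternary, C4 not α to a carbonyl) are untouched; the C3 descriptor changes from R to S only because the CIP ranking changes.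

**Compound list**
1 | methyl 3-(3,4-dimethoxyphenyl)propanoate | COC(=O)CCc1ccc(OC)c(OC)c1 | starting material
2 | dimethyl oxalate | COC(=O)C(=O)OC | starting material
3 | dimethyl 2-[(3,4-dimethoxyphenyl)methyl]-3-oxobutanedioate (racemic, keto/enol mixture) | COC(=O)C(=O)C(Cc1ccc(OC)c(OC)c1)C(=O)OC | intermediate
4 | methyl 3-[(3,4-dimethoxyphenyl)methyl]-4,5-dioxooxolane-3-carboxylate (racemic, not isolated) | COC(=O)C1(Cc2ccc(OC)c(OC)c2)COC(=O)C1=O | intermediate
5 | 4-[(3,4-dimethoxyphenyl)methyl]-3-hydroxyfuran-2(5H)-one (achiral enol) | COc1ccc(CC2=C(O)C(=O)OC2)cc1OC | intermediate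
6 | 4-(benzyloxy)-3-methoxybenzaldehyde | COc1cc(C=O)ccc1OCc1ccccc1 | starting material
7 | (4S)-4-[(3,4-dimethoxyphenyl)methyl]oxolane-2,3-dione (keto tautomer of 5, reacting enantiomer, not isolated) | O=C1C(=O)OC[C@@H]1Cc1ccc(OC)c(OC)c1 | intermediate
8 | Breslow intermediate: [4-(benzyloxy)-3-methoxyphenyl](hydroxy)methylidene adduct of the cis-2-(pentafluorophenyl)indeno-triazolo-oxazin-3-ylidene carbene (not isolated; configuration of the carbene not encoded in the SMILES) | COc1cc(C(O)=C2N(c3c(F)c(F)c(F)c(F)c3F)N=C3COC4Cc5ccccc5C4N23)ccc1OCc1ccccc1 | intermediate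
9 | (3R,4S)-3-[4-(benzyloxy)-3-methoxybenzoyl]-4-[(3,4-dimethoxyphenyl)methyl]-3-hydroxyoxolan-2-one | COc1cc(C(=O)[C@@]2(O)C(=O)OC[C@@H]2Cc2ccc(OC)c(OC)c2)ccc1OCc1ccccc1 | intermediate
10 | (3R,4S)-4-[(3,4-dimethoxyphenyl)methyl]-3-hydroxy-3-(4-hydroxy-3-methoxybenzoyl)oxolan-2-one (not isolated) | COc1cc(C(=O)[C@@]2(O)C(=O)OC[C@@H]2Cc2ccc(OC)c(OC)c2)ccc1O | intermediate
11 | (3R,4S)-4-[(3,4-dimethoxyphenyl)methyl]-3-hydroxy-3-[hydroxy(4-hydroxy-3-methoxyphenyl)methyl]oxolan-2-one (both carbinol epimers, not isolated) | COc1cc(C(O)[C@@]2(O)C(=O)OC[C@@H]2Cc2ccc(OC)c(OC)c2)ccc1O | intermediate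
12 | trachelogenin, (3S,4S)-4-[(3,4-dimethoxyphenyl)methyl]-3-hydroxy-3-[(4-hydroxy-3-methoxyphenyl)methyl]oxolan-2-one | COc1cc(C[C@@]2(O)C(=O)OC[C@@H]2Cc2ccc(OC)c(OC)c2)ccc1O | target

**Step count**
Total steps: 4. Longest linear sequence: 4 (1 → 3 → 5 → 9 → 12).

**Steps most likely to fail, with fallbacks**

Step 3 (key crossed benzoin). The keto tautomer 7 may be too scarce, or the carbene may not discriminate its enantiomers well enough. The fallback sets out from 5 and 6 and comes back to the route at 12.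
- Enol 5 is reduced by transfer hydrogenation with dynamic kinetic resolution through its keto tautomer, using RuCl(p-cymene)[(S,S)-TsNCHPhCHPhNH2] or its mirror image, HCO2H/Et3N, rt. This gives the cis hydroxy lactone (3S,4S)-4-[(3,4-dimethoxyphenyl)methyl]-3-hydroxyoxolan-2-one F1.
- Aldehyde 6 is reduced with NaBH4 to [4-(benzyloxy)-3-methoxyphenyl]methanol F2 and converted with PBr3 into 1-(benzyloxy)-4-(bromomethyl)-2-methoxybenzene F3.
- The dianion of F1 (LiN(i-Pr)2 2.2 equiv, THF/DMPU, −78 °C) is C-benzylated by F3 anti to the C4 substituent. This gives (3S,4S)-3-{[4-(benzyloxy)-3-methoxyphenyl]methyl}-4-[(3,4-dimethoxyphenyl)methyl]-3-hydroxyoxolan-2-one F4.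
- H2, Pd/C, EtOAc, rt removes the benzyl ether to give 12.

Step 4 (one-pot deoxygenation). The hindered aryl ketone may stall at 10 or 11, or the acidic medium may trigger a semipinacol shift of the 1,2-diol. The fallback sets out from 9 and comes back at 12.
- NaBH4 (MeOH/THF, −40 °C) reduces only the aryl ketone, giving (3R,4S)-3-{[4-(benzyloxy)-3-methoxyphenyl](hydroxy)methyl}-4-[(3,4-dimethoxyphenyl)methyl]-3-hydroxyoxolan-2-one F5.
- Ac2O/pyridine acetylates the secondary benzylic hydroxyl only, giving [4-(benzyloxy)-3-methoxyphenyl][(3R,4S)-4-[(3,4-dimethoxyphenyl)methyl]-3-hydroxy-2-oxooxolan-3-yl]methyl acetate F6.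
- H2, Pd/C, EtOAc, rt cleaves the benzylic acetate and the benzyl ether under neutral conditions to give 12.

Step 2 (hydroxymethylation, lactonisation, decarboxylation). Retro-Claisen cleavage of 4 by base, or arene hydroxymethylation by residual formaldehyde in hot acid, may lower the yield. The fallback sets out from 3 and comes back at 5.
- 3 is first hydrolysed and decarboxylated (2 M H2SO4, reflux) to 4-(3,4-dimethoxyphenyl)-2-oxobutanoic acid F7.
- The α-methylene group of F7 is then hydroxymethylated with aqueous formaldehyde (K2CO3, H2O, rt), and the γ-hydroxy keto acid lactonises on acidification to give 5.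

**Further compounds**
F1 | step 3 | (3S,4S)-4-[(3,4-dimethoxyphenyl)methyl]-3-hydroxyoxolan-2-one | O[C@@H]1C(=O)OC[C@@H]1Cc1ccc(OC)c(OC)c1
F2 | step 3 | [4-(benzyloxy)-3-methoxyphenyl]methanol | COc1cc(CO)ccc1OCc1ccccc1
F3 | step 3 | 1-(benzyloxy)-4-(bromomethyl)-2-methoxybenzene | COc1cc(CBr)ccc1OCc1ccccc1
F4 | step 3 | (3S,4S)-3-{[4-(benzyloxy)-3-methoxyphenyl]methyl}-4-[(3,4-dimethoxyphenyl)methyl]-3-hydroxyoxolan-2-one | COc1cc(C[C@@]2(O)C(=O)OC[C@@H]2Cc2ccc(OC)c(OC)c2)ccc1OCc1ccccc1
F5 | step 4 | (3R,4S)-3-{[4-(benzyloxy)-3-methoxyphenyl](hydroxy)methyl}-4-[(3,4-dimethoxyphenyl)methyl]-3-hydroxyoxolan-2-one (both carbinol epimers) | COc1cc(C(O)[C@@]2(O)C(=O)OC[C@@H]2Cc2ccc(OC)c(OC)c2)ccc1OCc1ccccc1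
F6 | step 4 | [4-(benzyloxy)-3-methoxyphenyl][(3R,4S)-4-[(3,4-dimethoxyphenyl)methyl]-3-hydroxy-2-oxooxolan-3-yl]methyl acetate (both epimers) | COc1cc(C(OC(C)=O)[C@@]2(O)C(=O)OC[C@@H]2Cc2ccc(OC)c(OC)c2)ccc1OCc1ccccc1
F7 | step 2 | 4-(3,4-dimethoxyphenyl)-2-oxobutanoic acid | COc1ccc(CCC(=O)C(=O)O)cc1OC
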